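## The problem

β-Collatolic acid (20) is a diaryl ether. One aryl group is a 6-methoxy-3-pentylisocoumarin (isochromen-1-one numbering C1–C8a; benzene ring B, lactone ring C) that carries the ether oxygen at C8, peri to the lactone carbonyl. The other is benzoic acid ring A, numbered here C1' (CO2H), C2' (OH), C3' (H), C4' (OH), C5' (ether oxygen) and C6' (2-oxoheptyl). The ether oxygen joins two electron-rich rings and has ortho substituents on both sides, so a late arene–oxygen coupling is the least attractive bond to form. The molecule has no stereocentre, so nothing has to be relayed; the difficulty is constitutional. Ring A is pentasubstituted, the two oxygens of the isocoumarin must be told apart, and of four acidic oxygen functions exactly one is methylated. Two groups limit the chemistry. The enol lactone is opened by hydroxide and its C3–C4 double bond can be hydrogenated. The C6' ketone closes onto the C1' carboxyl to a second isocoumarin whenever that carboxyl is an ester in base or the keto acid is dehydrated, so it must stay masked and the last steps must be neutral or mildly acidic. The enabling feature is that C1, C8a, C8, C7, C6, C5, C4a, C4 and C3 form a folded polyketide chain with oxygen on every second carbon, and the oxygen on C8 is the ether oxygen. A 4-aryloxy-2-pyrone already holds C1, C8a, C8, C7 and C6 with that oxygen on a vinylogous ester carbon, so the ether can be made by addition–elimination on a pyrone and ring B can then be folded around it.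

## Retrosynthesis

**End game, 20 back to 17.** The three O–benzyl bonds of 19, the two ketal C–O bonds of 18 and the O–CH3 bond at C6 of 18 are cut in turn. Benzyl is chosen for both phenols and the carboxyl because a single neutral hydrogenolysis then ends the synthesis without touching the lactone. The dioxolane is removed one step earlier, while the carboxyl is still an ester, so that the freed ketone never meets a free acid under acidic conditions. Phenol 17 has only one free hydroxyl, which makes the methylation unambiguous. These steps ask only for mild, non-basic conditions.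

**Key disconnection, 17 back to 14.** The C8a–C4a bond of ring B and the O2–C1 bond of ring C are cut, and C1 is rejoined to the C6 oxygen as a 2-pyrone. Cutting the ether C8–O instead would demand coupling of two hindered, electron-rich arenes. The pyrone cut removes both rings at once and leaves the ether oxygen on a vinylogous ester carbon. Precursor 14 has no ring B or C and no stereocentre, and its 2,4-dioxononyl chain maps onto C5, C4a, C4, C3 and the pentyl group. The forward reaction must open the lactone with alkoxide, close ring B by aldol condensation and not by Claisen acylation, and lactonise, all without exchanging the aryloxy group.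

**Side chain, 14 back to 11.** The C–C bond between the two carbonyl-flanked carbons at the hexanoyl end is cut first (14 to 13 and amide 4), then the bond between the pyrone methyl carbon and the acetyl carbon (13 to 11 and amide 12). A single C8 acylation would need the weakly nucleophilic pyrone anion to attack an ester that is itself an enolate. Two Weinreb acylations avoid this and reuse amide 4. The first needs only a silylamide base; the second needs a dianion and is the one step in which ring A meets an amide base of full strength.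

**Ether bond, 11 back to 8 and 10.** The C4(pyrone)–O bond is cut. Addition–elimination of a phenoxide on a 4-bromo-2-pyrone works at an unhindered sp2 carbon, unlike an arene coupling. Bromide 10 is one step from lactone 9. The forward step asks a di-ortho-substituted phenoxide to add at C4 and not at the lactone carbonyl.

**Ring A, 8 back to 1.** The C5'–O bond is traced to a C–Br bond (8 from 6 through boronate 7), the ketal to ketone 5, the C–C bond between the benzylic carbon and the ketone carbon to toluate 3 and amide 4, the C–Br bond to 2, and the three benzyl groups to orsellinic acid 1. Orsellinic acid supplies ring A with carboxyl, both phenols and the methyl group in place. Only one ring oxygen and one acyl group are added. The bromination must go to the ring carbon between methyl and benzyloxy, and the hindered C–Br bond must be converted to C–O in the presence of ester and ketal.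

## Roads not taken

**Alternative 1: ring A as a cyclohexanedione, aromatised late.** The cut runs through ring A at C1'–C6' and C2'–C3'. In the forward sense dibenzyl malonate A1 adds to the α-aryloxy enone A2, which already carries the finished isocoumarin, and the methyl ketone enolate then closes on a malonate ester to give dione A3. The merit is real: the ether oxygen is put on an aliphatic carbon by simple alkylation, and no alkoxide ever meets an aryloxy-pyrone. In these two respects it is safer than the chosen plan. Its weak points are specific to this target: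
- A2 is a β-substituted enone deactivated by its α-oxygen, so the conjugate addition should be slow and reversible.
- The malonate anion and the base for the ring closure meet a base-sensitive enol lactone.
- A3 has three stereocentres that are destroyed again.
- A3 lies two hydrogens below the arene, and the easiest way for such a ring to aromatise is loss of the aryloxy group, which would destroy the ether.

The chosen plan sets against this that ring B is born aromatic at the right oxidation level and that ring A is inherited intact from 1.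

**Alternative 2: ring B by Alder–Rickert reaction.** The cut is at C8–C8a and C5–C4a. The 1-aryloxy-3-silyloxycyclohexadiene A4 adds to the ester-bearing triple bond of methyl deca-2,4-diynoate A5, and the bicyclic adduct expels its two-carbon bridge to give benzoate A6. The regiochemistry follows from the polarised diene, the conditions are neutral, and nothing threatens the aryloxy group. On certainty of the ring-forming event this road is probably better than the alkoxide recyclisation. Against it:
- Ring C is not formed. The heptynyl benzoate still needs a 6-endo cyclisation that competes with 5-exo closure to an alkylidene phthalide.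
- The retro-cycloaddition needs high temperature.
- A4 requires a cross-conjugated dienolate made with a strong amide base in the presence of the ring A ketal, the same hazard as step 9.

The chosen plan offers both rings in one operation, an oxygen pattern that is already differentiated (C6–OH free, C8–O as ether) and a shorter sequence after the key step.

**Alternative 3: ring A by vinylketene benzannulation.** The cut is at C5'–C4', C3'–C2' and C2'–C1'. An amine base converts acid chloride A7 into an aryloxy(alkenyl)ketene, which adds to the siloxyalkyne A8, opens and recloses to phenol A9. Ring A appears fully substituted with complete regiocontrol, and its two phenols are differentiated. The chosen plan depends instead on a regioselective bromination and a hindered carbon–boron bond formation, so in this respect the benzannulation is the better design. Its cost lies in A7: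
- A7 is a racemic α-aryloxy acid with a trisubstituted alkene, a ketal and a tert-butyl ester. It needs many steps.
- It must be turned into an acid chloride without losing the acid-labile groups.
- The derived ketene is prone to dimerise.

The route builds from small pieces a ring that 1 supplies in one purchase. The chosen plan is shorter and uses the same hexanoyl amide 4 for both pentyl ketone units.

Key step: step 10

Assumption: 1, 4, 9 and 12 are purchased, and the keto ester 16 is taken to lactonise under the reaction and work-up conditions as its 8-alkoxy analogues do.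

## Steps

Step 1
Reactants: 1 orsellinic acid (2,4-dihydroxy-6-methylbenzoic acid)
Product: 2 benzyl 2,4-bis(benzyloxy)-6-methylbenzoate
Conditions: BnBr (3.5 equiv), K2CO3, DMF, rt → 60 °C
Reagents that add atoms: benzyl bromide, BrCc1ccccc1
Why: Exhaustive Williamson and carboxylate O-benzylation; warming is needed for the chelated ortho hydroxyl, and benzyl is chosen so that all three groups fall later in one neutral hydrogenolysis.

Step 2
Reactants: 2 benzyl 2,4-bis(benzyloxy)-6-methylbenzoate
Product: 3 benzyl 4,6-bis(benzyloxy)-3-bromo-2-methylbenzoate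
Conditions: NBS (1.05 equiv), MeCN, 0 °C → rt, dark
Reagents that add atoms: N-bromosuccinimide, O=C1CCC(=O)N1Br
Why: Electrophilic aromatic bromination; the carbon between methyl and benzyloxy (para to the other benzyloxy group) should be preferred over the carbon between the two benzyloxy groups, as in orcinol diethers, and ionic conditions avoid benzylic bromination.

Step 3
Reactants: 3 benzyl 4,6-bis(benzyloxy)-3-bromo-2-methylbenzoate; 4 N-methoxy-N-methylhexanamide
Product: 5 benzyl 4,6-bis(benzyloxy)-3-bromo-2-(2-oxoheptyl)benzoate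
Conditions: LiN(i-Pr)2 (1.3 equiv), THF, −78 °C; then 4, −78 °C; AcOH, −78 °C
Reagents that add atoms: none
Why: Lateral lithiation of an ortho-toluate and Weinreb ketone synthesis; the chelated adduct survives until the cold quench, which prevents over-addition and base-induced enol lactonisation, and the amide base does not exchange the aryl bromide, which has no ortho hydrogen.

Step 4
Reactants: 5 benzyl 4,6-bis(benzyloxy)-3-bromo-2-(2-oxoheptyl)benzoate
Product: 6 benzyl 4,6-bis(benzyloxy)-3-bromo-2-[(2-pentyl-1,3-dioxolan-2-yl)methyl]benzoate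
Conditions: (Me3SiOCH2)2, Me3SiOTf (5 mol %), CH2Cl2, −78 → −20 °C; pyridine
Reagents that add atoms: 1,2-bis(trimethylsilyloxy)ethane, C[Si](C)(C)OCCO[Si](C)(C)C
Why: Ketalisation with the bis-silyl ether of the diol under aprotic, cold conditions (Noyori conditions); this avoids the hot protic acid that could close the keto ester to an isocoumarin.

Step 5
Reactants: 6 benzyl 4,6-bis(benzyloxy)-3-bromo-2-[(2-pentyl-1,3-dioxolan-2-yl)methyl]benzoate
Product: 8 benzyl 4,6-bis(benzyloxy)-3-hydroxy-2-[(2-pentyl-1,3-dioxolan-2-yl)methyl]benzoate, via arylboronic pinacol ester 7 (not isolated)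
Conditions: B2pin2, Pd2(dba)3 (2 mol %), XPhos (8 mol %), KOAc, 1,4-dioxane, 100 °C; then 30% H2O2, 1 M NaOH, THF, 0 °C
Reagents that add atoms: hydrogen peroxide, OO (the phenol oxygen); bis(pinacolato)diboron, CC1(C)OB(OC1(C)C)B1OC(C)(C)C(C)(C)O1 (boryl group of 7 only)
Why: Miyaura borylation with a bulky biaryl phosphine, which is the ligand class suited to di-ortho-substituted, electron-rich bromides, followed by oxidation of the boronate; brief cold alkaline peroxide should spare the doubly ortho-substituted benzyl ester and the ketal.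

Step 6
Reactants: 9 4-hydroxy-6-methyl-2H-pyran-2-one
Product: 10 4-bromo-6-methyl-2H-pyran-2-one
Conditions: n-Bu4NBr, P2O5, toluene, 100 °C
Reagents that add atoms: tetrabutylammonium bromide, CCCC[N+](CCCC)(CCCC)CCCC.[Br-]
Why: Known bromodehydroxylation of the vinylogous acid; phosphorylation of the 4-hydroxyl and displacement by bromide give the vinylogous acyl bromide.

Step 7
Reactants: 8 benzyl 4,6-bis(benzyloxy)-3-hydroxy-2-[(2-pentyl-1,3-dioxolan-2-yl)methyl]benzoate; 10 4-bromo-6-methyl-2H-pyran-2-one
Product: 11 benzyl 4,6-bis(benzyloxy)-3-[(6-methyl-2-oxo-2H-pyran-4-yl)oxy]-2-[(2-pentyl-1,3-dioxolan-2-yl)methyl]benzoate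
Conditions: Cs2CO3, MeCN, rt → 50 °C
Reagents that add atoms: none
Why: Conjugate addition–elimination of a phenoxide at C4 of the 4-bromo-2-pyrone, the known entry to 4-aryloxy-6-methyl-2-pyrones; the flat, unhindered C4 should accept the di-ortho-substituted phenoxide, and loss of bromide is irreversible.

Step 8
Reactants: 11 benzyl 4,6-bis(benzyloxy)-3-[(6-methyl-2-oxo-2H-pyran-4-yl)oxy]-2-[(2-pentyl-1,3-dioxolan-2-yl)methyl]benzoate; 12 N-methoxy-N-methylacetamide
Product: 13 benzyl 4,6-bis(benzyloxy)-3-{[2-oxo-6-(2-oxopropyl)-2H-pyran-4-yl]oxy}-2-[(2-pentyl-1,3-dioxolan-2-yl)methyl]benzoate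
Conditions: LiN(SiMe3)2 (1.5 equiv), THF, −78 °C; then 12, −78 → −40 °C; AcOH
Reagents that add atoms: none
Why: Deprotonation of the pyrone 6-methyl group to its vinylogous enolate and Weinreb acylation at the exocyclic carbon; the silylamide is too weak a base to remove the benzylic hydrogens of ring A.

Step 9
Reactants: 13 benzyl 4,6-bis(benzyloxy)-3-{[2-oxo-6-(2-oxopropyl)-2H-pyran-4-yl]oxy}-2-[(2-pentyl-1,3-dioxolan-2-yl)methyl]benzoate; 4 N-methoxy-N-methylhexanamide
Product: 14 benzyl 4,6-bis(benzyloxy)-3-{[6-(2,4-dioxononyl)-2-oxo-2H-pyran-4-yl]oxy}-2-[(2-pentyl-1,3-dioxolan-2-yl)methyl]benzoate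
Conditions: LiN(SiMe3)2 (1.0 equiv) then LiN(i-Pr)2 (1.2 equiv), THF, −78 → −40 °C; then 4, −78 → −20 °C; AcOH
Reagents that add atoms: none
Why: γ-Acylation of a 1,3-dicarbonyl-type dianion: the first base removes the doubly activated pyrone CH2, the second forms the terminal enolate, which is the more nucleophilic site and gives a stable Weinreb adduct. The benzylic CH2 of ring A is secondary and sits between two ortho substituents and a quaternary ketal carbon, so it should be deprotonated more slowly.

Step 10
Reactants: 14 benzyl 4,6-bis(benzyloxy)-3-{[6-(2,4-dioxononyl)-2-oxo-2H-pyran-4-yl]oxy}-2-[(2-pentyl-1,3-dioxolan-2-yl)methyl]benzoate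
Product: 17 benzyl 4,6-bis(benzyloxy)-3-[(6-hydroxy-1-oxo-3-pentyl-1H-isochromen-8-yl)oxy]-2-[(2-pentyl-1,3-dioxolan-2-yl)methyl]benzoate, via ring-opened triketo enoate 15 (not isolated), via keto resorcylate 16 (not isolated)
Conditions: Mg(OMe)2 (5 equiv), MeOH–THF, 65 °C; then cold 0.5 M HCl to pH 4
Reagents that add atoms: methanol (from Mg(OMe)2), CO (present in 15 and 16 only; no reagent atom remains in 17)
Why: Mg(OMe)2 forms the magnesium chelate of the 2,4-dione, methoxide adds to the lactone carbonyl C1 and the pyrone opens to 15, held as a magnesium polyketide enolate. Deprotonation at C7 gives a dienolate whose α-carbon C8a attacks the chelate-activated C4a carbonyl in a 6-(enolexo)-exo-trig aldol, and dehydration with enolisation of the C6 ketone aromatises ring B to 16. The C3 enol oxygen then displaces methoxide at C1 in a 6-exo-trig acyl substitution and closes ring C. The closest known reaction type is the alkoxide-induced recyclisation of 4-methoxy-6-(2-oxoalkyl)- and 6-(2,4-dioxoalkyl)-2-pyrones to resorcylates and 6-hydroxy-8-methoxyisocoumarins. No stereocentre is formed. Methoxide must attack C1 and not C8 (pyrone C4); the electron-rich, di-ortho-substituted aryloxy group is a poor leaving group that shields its carbon, and magnesium-bound methoxide is weakly nucleophilic. Aldol must beat Claisen closure of C5 on C1; because the C8 oxygen is locked as an ether, C1 stays a weakly electrophilic vinylogous carbonate while C8a is the nucleophilic end of the dienolate. The dioxolane, the benzyl ethers and the doubly ortho-substituted benzyl ester of ring A should be inert to methanolic Mg(OMe)2.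

Step 11
Reactants: 17 benzyl 4,6-bis(benzyloxy)-3-[(6-hydroxy-1-oxo-3-pentyl-1H-isochromen-8-yl)oxy]-2-[(2-pentyl-1,3-dioxolan-2-yl)methyl]benzoate
Product: 18 benzyl 4,6-bis(benzyloxy)-3-[(6-methoxy-1-oxo-3-pentyl-1H-isochromen-8-yl)oxy]-2-[(2-pentyl-1,3-dioxolan-2-yl)methyl]benzoate
Conditions: MeI, K2CO3, acetone, rt → 40 °C
Reagents that add atoms: iodomethane, CI
Why: Williamson methylation of the only free phenol, which is acidic because it is para to the lactone carbonyl; anhydrous carbonate in acetone leaves the lactone and the hindered ester untouched.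

Step 12
Reactants: 18 benzyl 4,6-bis(benzyloxy)-3-[(6-methoxy-1-oxo-3-pentyl-1H-isochromen-8-yl)oxy]-2-[(2-pentyl-1,3-dioxolan-2-yl)methyl]benzoate
Product: 19 benzyl 4,6-bis(benzyloxy)-3-[(6-methoxy-1-oxo-3-pentyl-1H-isochromen-8-yl)oxy]-2-(2-oxoheptyl)benzoate
Conditions: 1 M HCl, THF, rt → 40 °C
Reagents that add atoms: water, O
Why: Acid-catalysed ketal hydrolysis; it is run while the carboxyl is still a benzyl ester, so the freed ketone cannot cyclodehydrate with a free acid, and dilute aqueous acid does not affect the enol lactone, diaryl ether or benzyl groups.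

Step 13
Reactants: 19 benzyl 4,6-bis(benzyloxy)-3-[(6-methoxy-1-oxo-3-pentyl-1H-isochromen-8-yl)oxy]-2-(2-oxoheptyl)benzoate
Product: 20 β-collatolic acid, 4,6-dihydroxy-3-[(6-methoxy-1-oxo-3-pentyl-1H-isochromen-8-yl)oxy]-2-(2-oxoheptyl)benzoic acid
Conditions: H2 (1 atm), 10% Pd/C, EtOAc, rt
Reagents that add atoms: none
Why: Hydrogenolysis of one benzyl ester and two aryl benzyl ethers under neutral conditions, stopped after uptake of three equivalents; the dialkyl ketone and the conjugated enol-lactone double bond should be reduced far more slowly at ambient pressure.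

## Compound list

1 | orsellinic acid (2,4-dihydroxy-6-methylbenzoic acid) | Cc1cc(O)cc(O)c1C(=O)O | starting material
2 | benzyl 2,4-bis(benzyloxy)-6-methylbenzoate | Cc1cc(OCc2ccccc2)cc(OCc2ccccc2)c1C(=O)OCc1ccccc1 | intermediate
3 | benzyl 4,6-bis(benzyloxy)-3-bromo-2-methylbenzoate | Cc1c(Br)c(OCc2ccccc2)cc(OCc2ccccc2)c1C(=O)OCc1ccccc1 | intermediate
4 | N-methoxy-N-methylhexanamide | CCCCCC(=O)N(C)OC | starting material
5 | benzyl 4,6-bis(benzyloxy)-3-bromo-2-(2-oxoheptyl)benzoate | CCCCCC(=O)Cc1c(Br)c(OCc2ccccc2)cc(OCc2ccccc2)c1C(=O)OCc1ccccc1 | intermediate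
6 | benzyl 4,6-bis(benzyloxy)-3-bromo-2-[(2-pentyl-1,3-dioxolan-2-yl)methyl]benzoate | CCCCCC1(Cc2c(Br)c(OCc3ccccc3)cc(OCc3ccccc3)c2C(=O)OCc2ccccc2)OCCO1 | intermediate
7 | benzyl 4,6-bis(benzyloxy)-2-[(2-pentyl-1,3-dioxolan-2-yl)methyl]-3-(4,4,5,5-tetramethyl-1,3,2-dioxaborolan-2-yl)benzoate (formed in the flask) | CCCCCC1(Cc2c(B3OC(C)(C)C(C)(C)O3)c(OCc3ccccc3)cc(OCc3ccccc3)c2C(=O)OCc2ccccc2)OCCO1 | intermediate
8 | benzyl 4,6-bis(benzyloxy)-3-hydroxy-2-[(2-pentyl-1,3-dioxolan-2-yl)methyl]benzoate | CCCCCC1(Cc2c(O)c(OCc3ccccc3)cc(OCc3ccccc3)c2C(=O)OCc2ccccc2)OCCO1 | intermediate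
9 | 4-hydroxy-6-methyl-2H-pyran-2-one | CC1=CC(O)=CC(=O)O1 | starting material
10 | 4-bromo-6-methyl-2H-pyran-2-one | CC1=CC(Br)=CC(=O)O1 | intermediate
11 | benzyl 4,6-bis(benzyloxy)-3-[(6-methyl-2-oxo-2H-pyran-4-yl)oxy]-2-[(2-pentyl-1,3-dioxolan-2-yl)methyl]benzoate | CC1=CC(Oc2c(CC3(CCCCC)OCCO3)c(C(=O)OCc3ccccc3)c(OCc3ccccc3)cc2OCc2ccccc2)=CC(=O)O1 | intermediate
12 | N-methoxy-N-methylacetamide | CC(=O)N(C)OC | starting material
13 | benzyl 4,6-bis(benzyloxy)-3-{[2-oxo-6-(2-oxopropyl)-2H-pyran-4-yl]oxy}-2-[(2-pentyl-1,3-dioxolan-2-yl)methyl]benzoate | CC(=O)CC1=CC(Oc2c(CC3(CCCCC)OCCO3)c(C(=O)OCc3ccccc3)c(OCc3ccccc3)cc2OCc2ccccc2)=CC(=O)O1 | intermediate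
14 | benzyl 4,6-bis(benzyloxy)-3-{[6-(2,4-dioxononyl)-2-oxo-2H-pyran-4-yl]oxy}-2-[(2-pentyl-1,3-dioxolan-2-yl)methyl]benzoate | CCCCCC(=O)CC(=O)CC1=CC(Oc2c(CC3(CCCCC)OCCO3)c(C(=O)OCc3ccccc3)c(OCc3ccccc3)cc2OCc2ccccc2)=CC(=O)O1 | intermediate
15 | methyl (2E)-3-aryloxy-5,7,9-trioxotetradec-2-enoate, aryl = 4,6-bis(benzyloxy)-3-(benzyloxycarbonyl)-2-[(2-pentyl-1,3-dioxolan-2-yl)methyl]phenyl (formed in the flask as its magnesium enolate) | COC(=O)/C=C(/Oc1c(CC2(CCCCC)OCCO2)c(C(=O)OCc2ccccc2)c(OCc2ccccc2)cc1OCc1ccccc1)CC(=O)CC(=O)CC(=O)CCCCC | intermediate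
16 | benzyl 4,6-bis(benzyloxy)-3-[5-hydroxy-2-(methoxycarbonyl)-3-(2-oxoheptyl)phenoxy]-2-[(2-pentyl-1,3-dioxolan-2-yl)methyl]benzoate (formed in the flask) | CCCCCC(=O)Cc1cc(O)cc(Oc2c(CC3(CCCCC)OCCO3)c(C(=O)OCc3ccccc3)c(OCc3ccccc3)cc2OCc2ccccc2)c1C(=O)OC | intermediate
17 | benzyl 4,6-bis(benzyloxy)-3-[(6-hydroxy-1-oxo-3-pentyl-1H-isochromen-8-yl)oxy]-2-[(2-pentyl-1,3-dioxolan-2-yl)methyl]benzoate | CCCCCc1cc2cc(O)cc(Oc3c(CC4(CCCCC)OCCO4)c(C(=O)OCc4ccccc4)c(OCc4ccccc4)cc3OCc3ccccc3)c2c(=O)o1 | intermediate
18 | benzyl 4,6-bis(benzyloxy)-3-[(6-methoxy-1-oxo-3-pentyl-1H-isochromen-8-yl)oxy]-2-[(2-pentyl-1,3-dioxolan-2-yl)methyl]benzoate | CCCCCc1cc2cc(OC)cc(Oc3c(CC4(CCCCC)OCCO4)c(C(=O)OCc4ccccc4)c(OCc4ccccc4)cc3OCc3ccccc3)c2c(=O)o1 | intermediate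
19 | benzyl 4,6-bis(benzyloxy)-3-[(6-methoxy-1-oxo-3-pentyl-1H-isochromen-8-yl)oxy]-2-(2-oxoheptyl)benzoate | CCCCCC(=O)Cc1c(Oc2cc(OC)cc3cc(CCCCC)oc(=O)c23)c(OCc2ccccc2)cc(OCc2ccccc2)c1C(=O)OCc1ccccc1 | intermediate
20 | β-collatolic acid, 4,6-dihydroxy-3-[(6-methoxy-1-oxo-3-pentyl-1H-isochromen-8-yl)oxy]-2-(2-oxoheptyl)benzoic acid | CCCCCC(=O)Cc1c(Oc2cc(OC)cc3cc(CCCCC)oc(=O)c23)c(O)cc(O)c1C(=O)O | target

## Step count and risks

Total: 13 steps. Longest linear sequence: 12 steps (steps 1–5 and 7–13, from 1 to 20); step 6 is a one-step branch.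

**Step 10 (key step).** The most likely failure is exchange of the aryloxy group for methoxide at the vinylogous ester carbon, before or after ring opening, which would release phenol 8. Next in likelihood are Claisen closure of C5 on C1 and incomplete lactonisation of 16. The fallback leaves the pyrone route and forms the ether last, on a finished isocoumarin. Methyl 2-bromo-4-methoxy-6-methylbenzoate F1, a simple bromotoluate taken as a building block, would be laterally lithiated with LiN(i-Pr)2 and acylated with amide 4 to give methyl 2-bromo-4-methoxy-6-(2-oxoheptyl)benzoate F2. Base-induced enol lactonisation would give 8-bromo-6-methoxy-3-pentyl-1H-isochromen-1-one F3. An Ullmann etherification of phenol 8 with F3 (CuI, picolinic acid, K3PO4, DMSO, 90 °C), helped by the ortho carbonyl of the bromide, would return to the route at 18.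

**Step 9.** The amide base may also deprotonate the benzylic CH2 of ring A. That anion could be acylated or could open the dioxolane by β-elimination. The fallback uses only monoanion chemistry, setting out from 11 and returning at 14. Commercial ethyl 3-hydroxyoctanoate would be silylated to ethyl 3-[(tert-butyldimethylsilyl)oxy]octanoate F4 and converted with MeNH(OMe)·HCl and i-PrMgCl into 3-[(tert-butyldimethylsilyl)oxy]-N-methoxy-N-methyloctanamide F5. The LiN(SiMe3)2-derived anion of 11 would be acylated with F5 to the silyloxy ketone, benzyl 4,6-bis(benzyloxy)-3-({6-[4-(tert-butyldimethylsilyloxy)-2-oxononyl]-2-oxo-2H-pyran-4-yl}oxy)-2-[(2-pentyl-1,3-dioxolan-2-yl)methyl]benzoate F6. HF·pyridine would give the hydroxy ketone, benzyl 4,6-bis(benzyloxy)-3-{[6-(4-hydroxy-2-oxononyl)-2-oxo-2H-pyran-4-yl]oxy}-2-[(2-pentyl-1,3-dioxolan-2-yl)methyl]benzoate F7, and oxidation with 2-iodoxybenzoic acid would give 14.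

**Step 5.** Oxidative addition and transmetalation at the di-ortho-substituted, electron-rich C–Br bond may be slow, so that protodebromination takes over. The fallback sets out from 6 and uses halogen–lithium exchange, which is insensitive to this hindrance. n-BuLi would be added at −78 °C to 6 in the presence of B(Oi-Pr)3 (in situ quench), giving after hydrolysis {4,6-bis(benzyloxy)-3-[(benzyloxy)carbonyl]-2-[(2-pentyl-1,3-dioxolan-2-yl)methyl]phenyl}boronic acid F8. Peroxide oxidation of F8 returns to 8.

**Step 3.** The benzylic anion next to bromine may undergo proton or halogen transfer, and the keto ester may close to an isocoumarin if the mixture warms before the quench. The fallback changes the order, setting out from 2 and returning at 6. Lateral lithiation of 2 and acylation with 4 would give benzyl 2,4-bis(benzyloxy)-6-(2-oxoheptyl)benzoate F9. Ketalisation as in step 4 would give benzyl 2,4-bis(benzyloxy)-6-[(2-pentyl-1,3-dioxolan-2-yl)methyl]benzoate F10, and bromination with NBS would give 6, at the cost of a more crowded bromination site.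

**Step 13.** Over-reduction of the C3–C4 double bond of the isocoumarin may compete if the hindered ethers cleave slowly. The fallback sets out from 19 and reaches 20 by Lewis-acid debenzylation (BCl3, pentamethylbenzene as cation scavenger, CH2Cl2, −78 °C), which leaves the non-chelated C6 methyl ether and the double bond alone. This fallback makes no new compound (F0).

## Further compounds

F1 | step 10 | methyl 2-bromo-4-methoxy-6-methylbenzoate | COC(=O)c1c(C)cc(OC)cc1Br
F2 | step 10 | methyl 2-bromo-4-methoxy-6-(2-oxoheptyl)benzoate | CCCCCC(=O)Cc1cc(OC)cc(Br)c1C(=O)OC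
F3 | step 10 | 8-bromo-6-methoxy-3-pentyl-1H-isochromen-1-one | CCCCCc1cc2cc(OC)cc(Br)c2c(=O)o1
F4 | step 9 | ethyl 3-[(tert-butyldimethylsilyl)oxy]octanoate (racemic) | CCCCCC(CC(=O)OCC)O[Si](C)(C)C(C)(C)C
F5 | step 9 | 3-[(tert-butyldimethylsilyl)oxy]-N-methoxy-N-methyloctanamide (racemic) | CCCCCC(CC(=O)N(C)OC)O[Si](C)(C)C(C)(C)C
F6 | step 9 | benzyl 4,6-bis(benzyloxy)-3-({6-[4-(tert-butyldimethylsilyloxy)-2-oxononyl]-2-oxo-2H-pyran-4-yl}oxy)-2-[(2-pentyl-1,3-dioxolan-2-yl)methyl]benzoate (racemic) | CCCCCC(CC(=O)CC1=CC(Oc2c(CC3(CCCCC)OCCO3)c(C(=O)OCc3ccccc3)c(OCc3ccccc3)cc2OCc2ccccc2)=CC(=O)O1)O[Si](C)(C)C(C)(C)C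
F7 | step 9 | benzyl 4,6-bis(benzyloxy)-3-{[6-(4-hydroxy-2-oxononyl)-2-oxo-2H-pyran-4-yl]oxy}-2-[(2-pentyl-1,3-dioxolan-2-yl)methyl]benzoate (racemic) | CCCCCC(O)CC(=O)CC1=CC(Oc2c(CC3(CCCCC)OCCO3)c(C(=O)OCc3ccccc3)c(OCc3ccccc3)cc2OCc2ccccc2)=CC(=O)O1
F8 | step 5 | {4,6-bis(benzyloxy)-3-[(benzyloxy)carbonyl]-2-[(2-pentyl-1,3-dioxolan-2-yl)methyl]phenyl}boronic acid | CCCCCC1(Cc2c(B(O)O)c(OCc3ccccc3)cc(OCc3ccccc3)c2C(=O)OCc2ccccc2)OCCO1
F9 | step 3 | benzyl 2,4-bis(benzyloxy)-6-(2-oxoheptyl)benzoate | CCCCCC(=O)Cc1cc(OCc2ccccc2)cc(OCc2ccccc2)c1C(=O)OCc1ccccc1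
F10 | step 3 | benzyl 2,4-bis(benzyloxy)-6-[(2-pentyl-1,3-dioxolan-2-yl)methyl]benzoate | CCCCCC1(Cc2cc(OCc3ccccc3)cc(OCc3ccccc3)c2C(=O)OCc2ccccc2)OCCO1
F0 | step 13 | none | none
A1 | alternative 1 | dibenzyl malonate | O=C(CC(=O)OCc1ccccc1)OCc1ccccc1
A2 | alternative 1 | (3Z)-3-[(6-methoxy-1-oxo-3-pentyl-1H-isochromen-8-yl)oxy]-5-(2-pentyl-1,3-dioxolan-2-yl)pent-3-en-2-one | CC(=O)/C(Oc1cc(OC)cc2cc(CCCCC)oc(=O)c12)=C/CC1(CCCCC)OCCO1
A3 | alternative 1 | benzyl 3-[(6-methoxy-1-oxo-3-pentyl-1H-isochromen-8-yl)oxy]-4,6-dioxo-2-[(2-pentyl-1,3-dioxolan-2-yl)methyl]cyclohexane-1-carboxylate (racemic, all-trans drawn) | [C@H]1(C(=O)OCc2ccccc2)C(=O)CC(=O)[C@@H](Oc2cc(OC)cc3cc(CCCCC)oc(=O)c23)[C@@H]1CC1(CCCCC)OCCO1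
A4 | alternative 2 | benzyl 4,6-bis(benzyloxy)-2-[(2-pentyl-1,3-dioxolan-2-yl)methyl]-3-{[3-(trimethylsilyloxy)cyclohexa-1,3-dien-1-yl]oxy}benzoate | C[Si](C)(C)OC1=CCCC(Oc2c(CC3(CCCCC)OCCO3)c(C(=O)OCc3ccccc3)c(OCc3ccccc3)cc2OCc2ccccc2)=C1
A5 | alternative 2 | methyl deca-2,4-diynoate | CCCCCC#CC#CC(=O)OC
A6 | alternative 2 | methyl 2-aryloxy-6-(hept-1-ynyl)-4-(trimethylsilyloxy)benzoate, aryl = protected ring A as in 8 | CCCCCC#Cc1cc(O[Si](C)(C)C)cc(Oc2c(CC3(CCCCC)OCCO3)c(C(=O)OCc3ccccc3)c(OCc3ccccc3)cc2OCc2ccccc2)c1C(=O)OC
A7 | alternative 3 | tert-butyl (2E)-5-chloro-4-[(6-methoxy-1-oxo-3-pentyl-1H-isochromen-8-yl)oxy]-5-oxo-3-[(2-pentyl-1,3-dioxolan-2-yl)methyl]pent-2-enoate (racemic) | ClC(=O)C(Oc1cc(OC)cc2cc(CCCCC)oc(=O)c12)/C(CC1(CCCCC)OCCO1)=C/C(=O)OC(C)(C)C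
A8 | alternative 3 | (triisopropylsilyloxy)ethyne | C#CO[Si](C(C)C)(C(C)C)C(C)C
A9 | alternative 3 | tert-butyl 6-hydroxy-3-[(6-methoxy-1-oxo-3-pentyl-1H-isochromen-8-yl)oxy]-2-[(2-pentyl-1,3-dioxolan-2-yl)methyl]-4-(triisopropylsilyloxy)benzoate | CCCCCC1(Cc2c(Oc3cc(OC)cc4cc(CCCCC)oc(=O)c34)c(O[Si](C(C)C)(C(C)C)C(C)C)cc(O)c2C(=O)OC(C)(C)C)OCCO1
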